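At the reading, 40 s after the start, I want the target in each flask.

    starting material → side product A (k1 = 0.019 /s)
    starting material + partner → side product B (k2 = 18 /M/s)
    starting material + partner → intermediate (k3 = 13 /M/s)
    partner + intermediate → target (k4 = 18 /M/s)
    intermediate → side product C (k5 = 0.30 /s)
    gas ⇌ partner, rate k6*(csat - [partner]) (k6 = 0.040 /s, csat = 3.4 mM)

| setting | south-east | south | north-east | south-west |
|---|---|---|---|---|
| starting material | 3.0 mM | 6.0 mM | 12 mM | 25 mM |
| gas | 3.4 mM (held) | 3.4 mM (held) | 3.4 mM (held) | 3.4 mM (held) |
| time | 40 s | 40 s | 40 s | 40 s |

1. [target] at the end for south-east, south, north-east, south-west, in this order
2. the course of these numbers from the first flask to the last (hardly changes / rises all the way / falls all the way / falls, then rises / rises, then falls)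

- at the start none of partner is dissolved
- "hardly changes" means that all values lie within two and a half points (for a concentration: within two and a half percent of the largest)
- run time (south-east): 40 s

The target costs two partners, one to make the intermediate and one to catch it. Even at saturation, partner catches the intermediate at 0.0612 /s, slower than the 0.30 /s at which it falls to side product C, so I take the target to grow as starting material times partner squared.

I compare south-east with its neighbour, south. South-east opens toward a fill of 30.1% and south toward 17.7%. The fill is the fraction of saturation at which transfer from the gas balances the two steps in which starting material takes up partner, the catching step set aside: the transfer coefficient over itself plus their summed constants times the starting material present. Charge times fill squared gives south 0.693 of the south-east pace at those opening fills.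

But the comparison drifts. At those fills I reckon starting material to decay at 0.0507 /s in south-east and 0.0377 /s in south, so I expect 13.2% and 22.2% of the charges left at the reading. With that much left I reckon the fills at 76.6% and 49.2%, and south at 1.39 of the south-east pace, higher than at the opening fills. I commit to south ending slightly above south-east in concentration, though with a smaller fraction of its charge turned into target.

The forecast gives 0.036 mM, 0.04 mM, 0.047 mM and 0.028 mM, with the course rises, then falls, saying that “in the richest flask it holds the partner so low” that the yield drops. It too puts south above south-east.

The flasks read 0.0430 mM, 0.0523 mM, 0.0453 mM and 0.0285 mM, and the course is rises, then falls, with south higher than the others, where the forecast has north-east highest. In south-east at 40.0 s, 11.0% of the charge is left and partner stands at 57.5% of saturation against a fill of 79.6%, while partner is made 2.73 times faster than it is used. In south-west at 20.0 s, with 60.7% of the charge left, the fill is 7.84% and partner stands at 7.46% of saturation.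

The constants used here stand for no real mixture; no experiment stands behind them.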